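Retrosynthesis: (a) cut the C19–O ester (acylation, then a Z-selective olefination builds the cinnamate C=C); (b) cut C13–C14 of the diene (enol triflate + vinylstannane) back to a methyl ketone, C8–O back to C8–H, and C11=C12 (Wittig) back to a C11 carbonyl on C9.
(c) Cut the decalin through two bonds of ring B at once, the ring-fusion bond C5–C10 and C8–C9 (labdane numbering). Ring B is a cyclohexane whose C6–C7 edge lies opposite C9–C10 and whose C9 bears the carbonyl-capable carbon C11, so with C6=C7 added it is a Diels–Alder retron; the four carbons C1–C4 of ring A are the tether between diene terminus C5 and dienophile carbon C10.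
Forward: linear assembly of an acyclic (2E,8E,10E)-trienimide (quaternary C4 aldehyde, then dienyl arm C5–C8/C17, then alkyne, then E-enoic acid C9–C11, then imide); one intramolecular Diels–Alder step closes ring A and ring B together; side chain and ester follow.
Stereochemistry: C4 from a Sharpless epoxide, relayed by a stereospecific 1,2-shift; C9 and C10 (absolute) from the (S)-4-benzyloxazolidinone; C5 and C8 (relative) from the endo transition state and the E,E-diene/E-dienophile geometries; C8–OH by C–H hydroxylation with retention; the Z-alkene from a diaryl phosphonoacetate.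

Key step: step 10

Remark: bicyclic compounds are described with labdane numbering (decalin C1–C10, side chain C11–C16 on C9, C17 on C8, C18/C19 on C4, C20 on C10; β is the face of C20); all stereochemical outcomes are predictions.

Step 1
Reactants: 1 5-chloropent-1-yne
Product: 3 (2E)-6-chloro-3-methylhex-2-en-1-ol, via alkenylalane 2 (not isolated)
Conditions: AlMe3 (2 equiv), Cp2ZrCl2 (0.2 equiv), CH2Cl2, 0 °C to rt; n-BuLi, THF, −78 °C; (CH2O)n, −78 °C to rt; 1 M HCl work-up
Reagents that add atoms: trimethylaluminium C[Al](C)C; formaldehyde (from paraformaldehyde) C=O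
Why: Zr-catalysed syn-carboalumination of the terminal alkyne puts Al at the terminus cis to the new methyl group, and hydroxymethylation of the derived alanate with retention should give the E-trisubstituted allylic alcohol.

Step 2
Reactants: 3 (2E)-6-chloro-3-methylhex-2-en-1-ol
Product: 4 [(2R,3R)-3-(3-chloropropyl)-3-methyloxiran-2-yl]methanol
Conditions: Ti(OiPr)4 (10 mol %), D-(−)-diethyl tartrate (12 mol %), t-BuOOH, 4 Å molecular sieves, CH2Cl2, −20 °C
Reagents that add atoms: tert-butyl hydroperoxide CC(C)(C)OO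
Why: Sharpless asymmetric epoxidation of the E-allylic alcohol with the D-tartrate should deliver oxygen to the face that gives the (2R,3R)-epoxide, which fixes the future C4.

Step 3
Reactants: 4 [(2R,3R)-3-(3-chloropropyl)-3-methyloxiran-2-yl]methanol
Product: 5 tert-butyl{[(2R,3R)-3-(3-chloropropyl)-3-methyloxiran-2-yl]methoxy}dimethylsilane
Conditions: t-BuMe2SiCl, imidazole, CH2Cl2, rt
Reagents that add atoms: tert-butyl(chloro)dimethylsilane CC(C)(C)[Si](C)(C)Cl
Why: Silyl ether formation at the primary alcohol provides the siloxymethyl group that migrates in the next step.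

Step 4
Reactants: 5 tert-butyl{[(2R,3R)-3-(3-chloropropyl)-3-methyloxiran-2-yl]methoxy}dimethylsilane
Product: 6 (2R)-2-{[tert-butyl(dimethyl)silyl]oxymethyl}-5-chloro-2-methylpentanal
Conditions: MeAl(OC6H2-4-Br-2,6-tBu2)2 (2 equiv, prepared beforehand from AlMe3 and the phenol), CH2Cl2, −78 to −40 °C; 1 M HCl work-up
Reagents that add atoms: none
Why: The bulky aluminium Lewis acid opens the epoxide at its tertiary carbon and the siloxymethyl group shifts anti to the leaving oxygen (semipinacol-type 1,2-shift of an epoxy silyl ether), so the epoxide chirality passes with inversion to the quaternary carbon (C4) and the former carbinol carbon becomes the aldehyde (C5).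

Step 5
Reactants: 7 (2E)-1-bromobut-2-ene
Product: 8 diethyl [(2E)-but-2-en-1-yl]phosphonate
Conditions: P(OEt)3, neat, 130 °C, bromoethane distilled off
Reagents that add atoms: triethyl phosphite CCOP(OCC)OCC
Why: Michaelis–Arbuzov reaction of the primary allylic bromide should give the allylic phosphonate with the E double bond kept.

Step 6
Reactants: 6 (2R)-2-{[tert-butyl(dimethyl)silyl]oxymethyl}-5-chloro-2-methylpentanal; 8 diethyl [(2E)-but-2-en-1-yl]phosphonate
Product: 9 tert-butyl{[(2S,3E,5E)-2-(3-chloropropyl)-2-methylhepta-3,5-dien-1-yl]oxy}dimethylsilane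
Conditions: n-BuLi, THF/DMPU, −78 °C to rt; aq. NH4Cl work-up
Reagents that add atoms: none
Why: Horner–Wadsworth–Emmons olefination with the lithiated allylic phosphonate (α-attack, then loss of phosphate) should form the new C5=C6 bond E and carry the crotyl E bond over, and the α-quaternary aldehyde cannot epimerise.

Step 7
Reactants: 9 tert-butyl{[(2S,3E,5E)-2-(3-chloropropyl)-2-methylhepta-3,5-dien-1-yl]oxy}dimethylsilane
Product: 10 tert-butyl(dimethyl){[(2S,3E,5E)-2-methyl-2-(pent-4-yn-1-yl)hepta-3,5-dien-1-yl]oxy}silane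
Conditions: LiC≡CH·H2NCH2CH2NH2, NaI (10 mol %), DMSO, rt
Reagents that add atoms: lithium acetylide (ethylenediamine complex) [Li+].[C-]#C
Why: SN2 alkylation of the acetylide by the primary chloride adds the two carbons that become C10 and C9.

Step 8
Reactants: 10 tert-butyl(dimethyl){[(2S,3E,5E)-2-methyl-2-(pent-4-yn-1-yl)hepta-3,5-dien-1-yl]oxy}silane
Product: 12 (2E,7S,8E,10E)-7-{[tert-butyl(dimethyl)silyl]oxymethyl}-3,7-dimethyldodeca-2,8,10-trienoic acid, via alkenylalane 11 (not isolated)
Conditions: AlMe3 (2.5 equiv), Cp2ZrCl2 (0.25 equiv), ClCH2CH2Cl, rt; n-BuLi, THF, −78 °C; CO2, −78 to 0 °C; cold 1 M HCl work-up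
Reagents that add atoms: trimethylaluminium C[Al](C)C; carbon dioxide O=C=O
Why: Zr-catalysed syn-carboalumination places the methyl group (C20) on C10 and Al on C9, and carboxylation of the alanate with retention should give the E acid with the chain trans to CO2H.

Step 9
Reactants: 12 (2E,7S,8E,10E)-7-{[tert-butyl(dimethyl)silyl]oxymethyl}-3,7-dimethyldodeca-2,8,10-trienoic acid; 13 (4S)-4-benzyl-1,3-oxazolidin-2-one
Product: 15 (4S)-4-benzyl-3-[(2E,7S,8E,10E)-7-{[tert-butyl(dimethyl)silyl]oxymethyl}-3,7-dimethyldodeca-2,8,10-trienoyl]-1,3-oxazolidin-2-one, via mixed anhydride 14 (not isolated)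
Conditions: t-BuCOCl, Et3N, THF, −20 °C; then 13, LiCl, −20 °C to rt
Reagents that add atoms: none
Why: N-Acylation of the oxazolidinone through the mixed pivalic anhydride should occur at the less hindered enoyl carbonyl and touches no stereocentre.

Step 10
Reactants: 15 (4S)-4-benzyl-3-[(2E,7S,8E,10E)-7-{[tert-butyl(dimethyl)silyl]oxymethyl}-3,7-dimethyldodeca-2,8,10-trienoyl]-1,3-oxazolidin-2-one
Product: 16 (4S)-4-benzyl-3-[19-(tert-butyldimethylsilyloxy)-12,13,14,15,16-pentanorlabd-6-en-11-oyl]-1,3-oxazolidin-2-one (5α-H; 9α-H; 8β-CH3; 10β-CH3; 4α-CH3)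
Conditions: Me2AlCl (1.5 equiv), CH2Cl2, −30 to 0 °C; 1 M HCl work-up at 0 °C
Reagents that add atoms: none
Why: Me2AlCl chelates both imide carbonyls, holds the enoyl unit s-cis and lowers its LUMO, and the tethered E,E-diene (C5=C6–C7=C8) adds to the E-dienophile (C9=C10) in a concerted, asynchronous [4+2] cycloaddition, the closest known type being the Lewis-acid-promoted, oxazolidinone-controlled intramolecular Diels–Alder reaction of 2,8,10-trienimides. Ring A closes by the C5–C10 bond as the four-carbon tether C1–C4 folds into a chair between the diene terminus and the inner dienophile carbon, and ring B is the new cyclohexene formed by C5–C10 together with C8–C9. C9 and C10 are set by the auxiliary, whose benzyl group shields one face of the chelated dienophile so that the diene should add to the other face; C5 and C8 follow from the endo transition state (carbonyl under the diene) and the fixed alkene geometries, which put C4 and C20 cis, C5–H and C20 trans (trans ring fusion) and C17 cis to C11. C4 is already in place, and with the face fixed by the auxiliary its CH2OSi group ends up axial, cis to C20. The step needs endo over exo closure and one diene face: the chelated, activated imide should secure the first and the auxiliary the second, while the tether length allows only the fused ring system.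

Step 11
Reactants: 16 (4S)-4-benzyl-3-[19-(tert-butyldimethylsilyloxy)-12,13,14,15,16-pentanorlabd-6-en-11-oyl]-1,3-oxazolidin-2-one
Product: 17 19-(tert-butyldimethylsilyloxy)-12,13,14,15,16-pentanorlabd-6-en-11-ol (8β-CH3; 8α-H)
Conditions: LiBH4 (2 equiv), MeOH (2 equiv), Et2O, 0 °C
Reagents that add atoms: none
Why: Reductive removal of the oxazolidinone auxiliary by hydride attack at the exocyclic imide carbonyl should give the primary alcohol, return the auxiliary and leave C9 untouched.

Step 12
Reactants: 17 19-(tert-butyldimethylsilyloxy)-12,13,14,15,16-pentanorlabd-6-en-11-ol (8β-CH3; 8α-H)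
Product: 18 19-(tert-butyldimethylsilyloxy)-12,13,14,15,16-pentanorlabd-6-en-11-al (8β-CH3; 8α-H)
Conditions: Dess–Martin periodinane, CH2Cl2, rt
Reagents that add atoms: none
Why: Dess–Martin oxidation under near-neutral conditions should give the aldehyde without epimerising C9.

Step 13
Reactants: 18 19-(tert-butyldimethylsilyloxy)-12,13,14,15,16-pentanorlabd-6-en-11-al (8β-CH3; 8α-H); 19 1-(triphenyl-λ5-phosphanylidene)propan-2-one
Product: 20 (11E)-19-(tert-butyldimethylsilyloxy)-14,15-dinorlabda-6,11-dien-13-one (8β-CH3; 8α-H)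
Conditions: toluene, 90 °C
Reagents that add atoms: none
Why: Wittig olefination with the stabilised, weakly basic ylide should add C12, C13 and C16 as an E-enone.

Step 14
Reactants: 20 (11E)-19-(tert-butyldimethylsilyloxy)-14,15-dinorlabda-6,11-dien-13-one (8β-CH3; 8α-H)
Product: 21 19-(tert-butyldimethylsilyloxy)-14,15-dinorlabdan-13-one (8β-CH3; 8α-H)
Conditions: H2 (1 atm), Pd/C, EtOAc, rt
Reagents that add atoms: none
Why: Heterogeneous catalytic hydrogenation should saturate both C6=C7 and C11=C12, creates no stereocentre and removes every alkene before the oxidation.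

Step 15
Reactants: 21 19-(tert-butyldimethylsilyloxy)-14,15-dinorlabdan-13-one (8β-CH3; 8α-H)
Product: 22 19-(tert-butyldimethylsilyloxy)-8α-hydroxy-14,15-dinorlabdan-13-one
Conditions: methyl(trifluoromethyl)dioxirane (1.5 equiv, solution in 1,1,1-trifluoroacetone), CH2Cl2, −20 to 0 °C
Reagents that add atoms: methyl(trifluoromethyl)dioxirane CC1(OO1)C(F)(F)F
Why: Dioxirane C–H hydroxylation inserts oxygen with retention and should prefer the equatorial tertiary C8–H, whose oxidation relieves the syn-diaxial C17/C20 strain, over the axial C5–H and C9–H flanked by quaternary carbons and over C–H bonds deactivated by the ketone and the silyl ether.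

Step 16
Reactants: 22 19-(tert-butyldimethylsilyloxy)-8α-hydroxy-14,15-dinorlabdan-13-one
Product: 23 19-(tert-butyldimethylsilyloxy)-8α-(trimethylsilyloxy)-14,15-dinorlabdan-13-one
Conditions: 1-(trimethylsilyl)imidazole, CH2Cl2, rt
Reagents that add atoms: 1-(trimethylsilyl)imidazole C[Si](C)(C)n1ccnc1
Why: Silyl transfer from the N-silylimidazole masks the tertiary alcohol so that it cannot add to the ketone or consume base in the enolisation.

Step 17
Reactants: 23 19-(tert-butyldimethylsilyloxy)-8α-(trimethylsilyloxy)-14,15-dinorlabdan-13-one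
Product: 25 19-(tert-butyldimethylsilyloxy)-8α-(trimethylsilyloxy)-14,15-dinorlabd-13(16)-en-13-yl trifluoromethanesulfonate, via potassium enolate 24 (not isolated)
Conditions: KN(SiMe3)2, THF, −78 °C; PhNTf2, −78 to 0 °C; aq. NH4Cl work-up
Reagents that add atoms: N-phenylbis(trifluoromethanesulfonimide) FC(F)(F)S(=O)(=O)N(c1ccccc1)S(=O)(=O)C(F)(F)F
Why: Kinetic deprotonation of the methyl ketone at the methyl group (C16) and O-sulfonylation of the enolate should give the terminal enol triflate.

Step 18
Reactants: 25 19-(tert-butyldimethylsilyloxy)-8α-(trimethylsilyloxy)-14,15-dinorlabd-13(16)-en-13-yl trifluoromethanesulfonate; 26 tributyl(ethenyl)stannane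
Product: 27 19-(tert-butyldimethylsilyloxy)-8α-(trimethylsilyloxy)labda-13(16),14-diene
Conditions: Pd(PPh3)4 (5 mol %), LiCl (3 equiv), THF, 65 °C
Reagents that add atoms: none
Why: Stille coupling of the enol triflate with the vinylstannane should form C13–C14 and with it the 2-substituted buta-1,3-diene.

Step 19
Reactants: 27 19-(tert-butyldimethylsilyloxy)-8α-(trimethylsilyloxy)labda-13(16),14-diene
Product: 28 labda-13(16),14-diene-8α,19-diol
Conditions: Bu4NF (3 equiv), THF, rt to 40 °C
Reagents that add atoms: none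
Why: Fluoride-induced desilylation should cleave both silyl ethers without touching the diene.

Step 20
Reactants: 28 labda-13(16),14-diene-8α,19-diol; 29 bromoacetyl bromide
Product: 30 8α-hydroxylabda-13(16),14-dien-19-yl bromoacetate
Conditions: pyridine, CH2Cl2, −20 °C
Reagents that add atoms: none
Why: Acylation by the acyl bromide should take the primary C19 alcohol and leave the hindered tertiary C8 alcohol.

Step 21
Reactants: 30 8α-hydroxylabda-13(16),14-dien-19-yl bromoacetate
Product: 31 8α-hydroxylabda-13(16),14-dien-19-yl (diphenoxyphosphoryl)acetate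
Conditions: (PhO)2P(O)H, Et3N, CH2Cl2, 0 °C to rt
Reagents that add atoms: diphenyl phosphite O=[PH](Oc1ccccc1)Oc1ccccc1
Why: Michaelis–Becker-type P-alkylation of the phosphite anion by the α-bromo ester should give the diaryl phosphonoacetate under mild base.

Step 22
Reactants: 31 8α-hydroxylabda-13(16),14-dien-19-yl (diphenoxyphosphoryl)acetate; 32 4-{[tert-butyl(dimethyl)silyl]oxy}benzaldehyde
Product: 33 8α-hydroxylabda-13(16),14-dien-19-yl (2Z)-3-(4-{[tert-butyl(dimethyl)silyl]oxy}phenyl)prop-2-enoate
Conditions: NaH (1.1 equiv), THF, −78 °C; then 32, −78 to 0 °C; aq. NH4Cl work-up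
Reagents that add atoms: none
Why: Horner–Wadsworth–Emmons olefination with a diaryl phosphonoacetate collapses fast from the kinetic adduct because of the electron-poor aryloxy groups and should therefore give the Z-cinnamate.

Step 23
Reactants: 33 8α-hydroxylabda-13(16),14-dien-19-yl (2Z)-3-(4-{[tert-butyl(dimethyl)silyl]oxy}phenyl)prop-2-enoate
Product: 34 8α-hydroxylabda-13(16),14-dien-19-yl (2Z)-3-(4-hydroxyphenyl)prop-2-enoate (CNP0197278.1)
Conditions: Bu4NF, AcOH (1:1), THF, 0 °C
Reagents that add atoms: none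
Why: Buffered fluoride cleavage of the aryl silyl ether should free the phenol without ester cleavage or Z-to-E isomerisation.

Compound list
1 | 5-chloropent-1-yne | C#CCCCCl | starting material
2 | dimethyl[(1E)-5-chloro-2-methylpent-1-en-1-yl]alumane | C[Al](C)/C=C(\C)CCCCl | intermediate
3 | (2E)-6-chloro-3-methylhex-2-en-1-ol | OC/C=C(\C)CCCCl | intermediate
4 | [(2R,3R)-3-(3-chloropropyl)-3-methyloxiran-2-yl]methanol | OC[C@H]1O[C@]1(C)CCCCl | intermediate
5 | tert-butyl{[(2R,3R)-3-(3-chloropropyl)-3-methyloxiran-2-yl]methoxy}dimethylsilane | CC(C)(C)[Si](C)(C)OC[C@H]1O[C@]1(C)CCCCl | intermediate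
6 | (2R)-2-{[tert-butyl(dimethyl)silyl]oxymethyl}-5-chloro-2-methylpentanal | ClCCC[C@](C)(CO[Si](C)(C)C(C)(C)C)C=O | intermediate
7 | (2E)-1-bromobut-2-ene | C/C=C/CBr | starting material
8 | diethyl [(2E)-but-2-en-1-yl]phosphonate | CCOP(=O)(C/C=C/C)OCC | intermediate
9 | tert-butyl{[(2S,3E,5E)-2-(3-chloropropyl)-2-methylhepta-3,5-dien-1-yl]oxy}dimethylsilane | ClCCC[C@](C)(CO[Si](C)(C)C(C)(C)C)/C=C/C=C/C | intermediate
10 | tert-butyl(dimethyl){[(2S,3E,5E)-2-methyl-2-(pent-4-yn-1-yl)hepta-3,5-dien-1-yl]oxy}silane | C#CCCC[C@](C)(CO[Si](C)(C)C(C)(C)C)/C=C/C=C/C | intermediate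
11 | dimethyl[(1E,6S,7E,9E)-6-{[tert-butyl(dimethyl)silyl]oxymethyl}-2,6-dimethylundeca-1,7,9-trien-1-yl]alumane | C[Al](C)/C=C(\C)CCC[C@](C)(CO[Si](C)(C)C(C)(C)C)/C=C/C=C/C | intermediate
12 | (2E,7S,8E,10E)-7-{[tert-butyl(dimethyl)silyl]oxymethyl}-3,7-dimethyldodeca-2,8,10-trienoic acid | OC(=O)/C=C(\C)CCC[C@](C)(CO[Si](C)(C)C(C)(C)C)/C=C/C=C/C | intermediate
13 | (4S)-4-benzyl-1,3-oxazolidin-2-one | O=C1N[C@@H](Cc2ccccc2)CO1 | starting material
14 | mixed anhydride of acid 12 with 2,2-dimethylpropanoic acid | CC(C)(C)C(=O)OC(=O)/C=C(\C)CCC[C@](C)(CO[Si](C)(C)C(C)(C)C)/C=C/C=C/C | intermediate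
15 | (4S)-4-benzyl-3-[(2E,7S,8E,10E)-7-{[tert-butyl(dimethyl)silyl]oxymethyl}-3,7-dimethyldodeca-2,8,10-trienoyl]-1,3-oxazolidin-2-one | O=C(/C=C(\C)CCC[C@](C)(CO[Si](C)(C)C(C)(C)C)/C=C/C=C/C)N1[C@@H](Cc2ccccc2)COC1=O | intermediate
16 | (4S)-4-benzyl-3-[19-(tert-butyldimethylsilyloxy)-12,13,14,15,16-pentanorlabd-6-en-11-oyl]-1,3-oxazolidin-2-one (5α-H; 9α-H; 8β-CH3; 10β-CH3; 4α-CH3) | O=C(N1[C@@H](Cc2ccccc2)COC1=O)[C@@H]1[C@@]2(C)CCC[C@](C)(CO[Si](C)(C)C(C)(C)C)[C@@H]2C=C[C@@H]1C | intermediate
17 | 19-(tert-butyldimethylsilyloxy)-12,13,14,15,16-pentanorlabd-6-en-11-ol (8β-CH3; 8α-H) | OC[C@@H]1[C@@]2(C)CCC[C@](C)(CO[Si](C)(C)C(C)(C)C)[C@@H]2C=C[C@@H]1C | intermediate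
18 | 19-(tert-butyldimethylsilyloxy)-12,13,14,15,16-pentanorlabd-6-en-11-al (8β-CH3; 8α-H) | O=C[C@@H]1[C@@]2(C)CCC[C@](C)(CO[Si](C)(C)C(C)(C)C)[C@@H]2C=C[C@@H]1C | intermediate
19 | 1-(triphenyl-λ5-phosphanylidene)propan-2-one | CC(=O)C=P(c1ccccc1)(c1ccccc1)c1ccccc1 | starting material
20 | (11E)-19-(tert-butyldimethylsilyloxy)-14,15-dinorlabda-6,11-dien-13-one (8β-CH3; 8α-H) | CC(=O)/C=C/[C@@H]1[C@@]2(C)CCC[C@](C)(CO[Si](C)(C)C(C)(C)C)[C@@H]2C=C[C@@H]1C | intermediate
21 | 19-(tert-butyldimethylsilyloxy)-14,15-dinorlabdan-13-one (8β-CH3; 8α-H) | CC(=O)CC[C@@H]1[C@@]2(C)CCC[C@](C)(CO[Si](C)(C)C(C)(C)C)[C@@H]2CC[C@@H]1C | intermediate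
22 | 19-(tert-butyldimethylsilyloxy)-8α-hydroxy-14,15-dinorlabdan-13-one | CC(=O)CC[C@@H]1[C@@]2(C)CCC[C@](C)(CO[Si](C)(C)C(C)(C)C)[C@@H]2CC[C@@]1(C)O | intermediate
23 | 19-(tert-butyldimethylsilyloxy)-8α-(trimethylsilyloxy)-14,15-dinorlabdan-13-one | CC(=O)CC[C@@H]1[C@@]2(C)CCC[C@](C)(CO[Si](C)(C)C(C)(C)C)[C@@H]2CC[C@@]1(C)O[Si](C)(C)C | intermediate
24 | potassium 13(16)-enolate of ketone 23 | [K+].[O-]C(=C)CC[C@@H]1[C@@]2(C)CCC[C@](C)(CO[Si](C)(C)C(C)(C)C)[C@@H]2CC[C@@]1(C)O[Si](C)(C)C | intermediate
25 | 19-(tert-butyldimethylsilyloxy)-8α-(trimethylsilyloxy)-14,15-dinorlabd-13(16)-en-13-yl trifluoromethanesulfonate | C=C(OS(=O)(=O)C(F)(F)F)CC[C@@H]1[C@@]2(C)CCC[C@](C)(CO[Si](C)(C)C(C)(C)C)[C@@H]2CC[C@@]1(C)O[Si](C)(C)C | intermediate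
26 | tributyl(ethenyl)stannane | C=C[Sn](CCCC)(CCCC)CCCC | starting material
27 | 19-(tert-butyldimethylsilyloxy)-8α-(trimethylsilyloxy)labda-13(16),14-diene | C=CC(=C)CC[C@@H]1[C@@]2(C)CCC[C@](C)(CO[Si](C)(C)C(C)(C)C)[C@@H]2CC[C@@]1(C)O[Si](C)(C)C | intermediate
28 | labda-13(16),14-diene-8α,19-diol | C=CC(=C)CC[C@@H]1[C@@]2(C)CCC[C@](C)(CO)[C@@H]2CC[C@@]1(C)O | intermediate
29 | bromoacetyl bromide | BrCC(Br)=O | starting material
30 | 8α-hydroxylabda-13(16),14-dien-19-yl bromoacetate | C=CC(=C)CC[C@@H]1[C@@]2(C)CCC[C@](C)(COC(=O)CBr)[C@@H]2CC[C@@]1(C)O | intermediate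
31 | 8α-hydroxylabda-13(16),14-dien-19-yl (diphenoxyphosphoryl)acetate | C=CC(=C)CC[C@@H]1[C@@]2(C)CCC[C@](C)(COC(=O)CP(=O)(Oc3ccccc3)Oc3ccccc3)[C@@H]2CC[C@@]1(C)O | intermediate
32 | 4-{[tert-butyl(dimethyl)silyl]oxy}benzaldehyde | O=Cc1ccc(O[Si](C)(C)C(C)(C)C)cc1 | starting material
33 | 8α-hydroxylabda-13(16),14-dien-19-yl (2Z)-3-(4-{[tert-butyl(dimethyl)silyl]oxy}phenyl)prop-2-enoate | C=CC(=C)CC[C@@H]1[C@@]2(C)CCC[C@](C)(COC(=O)/C=C\c3ccc(O[Si](C)(C)C(C)(C)C)cc3)[C@@H]2CC[C@@]1(C)O | intermediate
34 | 8α-hydroxylabda-13(16),14-dien-19-yl (2Z)-3-(4-hydroxyphenyl)prop-2-enoate (CNP0197278.1) | C=CC(=C)CC[C@@H]1[C@@]2(C)CCC[C@](C)(COC(=O)/C=C\c3ccc(O)cc3)[C@@H]2CC[C@@]1(C)O | target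

Total step count: 23. Longest linear sequence: 22 steps (steps 1–4 and 6–23, from 5-chloropent-1-yne; step 5 is a side branch).

Steps most likely to fail

Step 10. The cycloaddition may be slow because the dienophile is β,β-disubstituted, and the exo (cis-fused) closure may compete because the C19 group and C20 come into 1,3-diaxial contact in the endo transition state. Facial control may also erode if the preset C4 centre works against the auxiliary. The fallback changes the activation from a neutral chelate to a cation. It sets out from acid 12, which LiAlH4 (THF, 0 °C) should reduce to (2E,7S,8E,10E)-7-{[tert-butyl(dimethyl)silyl]oxymethyl}-3,7-dimethyldodeca-2,8,10-trien-1-ol F1. MnO2 (CH2Cl2) would oxidise this to the trienal F2, and enantiopure anti-pentane-2,4-diol with pyridinium p-toluenesulfonate (benzene, reflux) would convert the aldehyde into the trans-4,6-dimethyl-1,3-dioxane acetal F3. Me3SiOTf (CH2Cl2, −78 °C) would then open the acetal to an alkoxy-substituted allyl cation, a far stronger dienophile. The ionic Diels–Alder reaction and re-closure of the acetal should give the bicyclic acetal F4, and dilute aqueous acid would free aldehyde 18, where the route is rejoined (steps 10–12 are bypassed). The enantiomer of the diol would be fixed after a test of its sense of induction.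

Step 15. Oxygen transfer may go to other C–H bonds (ring-A methylenes, C9–H), to the CH2 next to the silyl ether, or on to over-oxidation. The fallback replaces innate C–H reactivity by enzyme control. It sets out from ketone 21, which would be hydroxylated with a cytochrome P450 monooxygenase, chosen from a panel of engineered P450 BM3 variants (whole cells or lysate, NADPH recycled by glucose dehydrogenase and glucose, O2, buffer with co-solvent, rt). The binding pocket would select C8–H and oxygen rebound proceeds with retention, giving 22, where the route is rejoined. No new compound is made on this path (F0).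

Step 11. Hydride may attack the ring carbonyl of the oxazolidinone (endocyclic cleavage) because the exocyclic carbonyl on C9 is flanked by C10 and C8, or the reduction may stall. The fallback uses thiolysis and thioester reduction instead of direct hydride cleavage. It sets out from imide 16, from which LiSEt (from EtSH and n-BuLi, THF, 0 °C) should displace the auxiliary to give S-ethyl 19-(tert-butyldimethylsilyloxy)-12,13,14,15,16-pentanorlabd-6-ene-11-thioate F5. Fukuyama reduction (Et3SiH, Pd/C, acetone, rt) would convert the thioester directly into aldehyde 18, where the route is rejoined (step 12 is bypassed).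

Further compounds
F1 | step 10 | (2E,7S,8E,10E)-7-{[tert-butyl(dimethyl)silyl]oxymethyl}-3,7-dimethyldodeca-2,8,10-trien-1-ol | OC/C=C(\C)CCC[C@](C)(CO[Si](C)(C)C(C)(C)C)/C=C/C=C/C
F2 | step 10 | (2E,7S,8E,10E)-7-{[tert-butyl(dimethyl)silyl]oxymethyl}-3,7-dimethyldodeca-2,8,10-trienal | O=C/C=C(\C)CCC[C@](C)(CO[Si](C)(C)C(C)(C)C)/C=C/C=C/C
F3 | step 10 | trans-4,6-dimethyl-1,3-dioxane acetal of trienal F2 (hand of the diol unit not drawn here or in F4) | CC1CC(C)OC(/C=C(\C)CCC[C@](C)(CO[Si](C)(C)C(C)(C)C)/C=C/C=C/C)O1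
F4 | step 10 | trans-4,6-dimethyl-1,3-dioxane acetal of aldehyde 18 | CC1CC(C)OC(O1)[C@@H]1[C@@]2(C)CCC[C@](C)(CO[Si](C)(C)C(C)(C)C)[C@@H]2C=C[C@@H]1C
F0 | step 15 | none | none
F5 | step 11 | S-ethyl 19-(tert-butyldimethylsilyloxy)-12,13,14,15,16-pentanorlabd-6-ene-11-thioate (8β-CH3; 8α-H) | CCSC(=O)[C@@H]1[C@@]2(C)CCC[C@](C)(CO[Si](C)(C)C(C)(C)C)[C@@H]2C=C[C@@H]1C
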